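## Retrosynthetic overview

1. The target is opened at C8–C16: conjugate hydride addition at C9 of an eleven-membered enone and transannular Michael addition form the cyclopentane and the eight-membered ring last.
2. The ether bridge C16–O–C12 (2-oxabicyclo[2.2.2]octane) comes from O-demethylation of a methyl tetronate and opening of a C11/C12 epoxide, itself made from a cyclohexene.
3. The cyclohexene and the eleven-membered ring come together from one intramolecular Diels–Alder reaction of an acyclic trienone carrying a 3-acyl-5-methylene tetronate (bonds C10–C15 and C13–C14).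
4. The trienone comes from a crossed aldol condensation (C8–C9) of a C1–C8 methyl ketone with (2E,4E)-4-methylhexa-2,4-dienal; the methyl ketone comes from addition of a 3-lithiated 5-methylene tetronate to a C3 aldehyde (C2–C3).
5. Building blocks: meso-2,4-dimethylglutaric anhydride (enzymatic desymmetrisation sets C4 and C6), methyl tetronate (the butenolide ring is bought) and tiglic aldehyde.

Assumption: atoms carry abyssomicin numbering (C1 lactone carbonyl, C2, C3 enol carbon, C4–C14 along the chain, C15 spiro carbon, C16 ether-bearing carbon); furanone C2, C3, C4, C5 and the exocyclic CH2 become C1, C2, C16, C15 and C14.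

## Route

Step 1
Reactants: 1 meso-2,4-dimethylglutaric anhydride
Product: 2 meso-2,4-dimethylpentane-1,5-diol
Conditions: LiAlH4, THF, 0 °C to reflux; then H2O
Reagents that add atoms: none
Why: LiAlH4 reduces both anhydride carbonyls to primary alcohols (hydride reduction) without touching the two methyl-bearing carbons, so the meso relationship that becomes the syn C4/C6 pair is kept.

Step 2
Reactants: 2 meso-2,4-dimethylpentane-1,5-diol
Product: 3 (2S,4R)-5-hydroxy-2,4-dimethylpentyl acetate
Conditions: Pseudomonas fluorescens lipase (Amano AK), vinyl acetate, THF, rt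
Reagents that add atoms: vinyl acetate C=COC(C)=O
Why: Irreversible lipase transesterification (enzymatic desymmetrisation of a meso diol) acetylates only the hydroxymethyl arm on the S-configured carbon, which fixes both methyl centres in high ee (acetate end = future C3/C4 with 4S, free alcohol end = future C6/C7 with 6R).

Step 3
Reactants: 3 (2S,4R)-5-hydroxy-2,4-dimethylpentyl acetate
Product: 4 (2S,4R)-2,4-dimethyl-5-oxopentyl acetate
Conditions: Dess–Martin periodinane, CH2Cl2, 0 °C to rt
Reagents that add atoms: none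
Why: Dess–Martin oxidation gives the aldehyde under non-basic conditions, so the adjacent C6 centre is not epimerised and the acetate survives.

Step 4
Reactants: 4 (2S,4R)-2,4-dimethyl-5-oxopentyl acetate
Product: 5 (2S,4R)-5-hydroxy-2,4-dimethylhexyl acetate (C5 epimers)
Conditions: MeMgBr (1.1 equiv), Et2O, −78 °C; then H2O
Reagents that add atoms: methylmagnesium bromide C[Mg]Br
Why: Grignard addition to the aldehyde at −78 °C is far faster than attack on the primary acetate, and the new C7 carbinol centre is an inconsequential epimer mixture because it is oxidised in step 13.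

Step 5
Reactants: 5 (2S,4R)-5-hydroxy-2,4-dimethylhexyl acetate
Product: 6 (2S,4R)-2,4-dimethyl-5-(triethylsilyloxy)hexyl acetate
Conditions: Et3SiCl, imidazole, CH2Cl2, 0 °C
Reagents that add atoms: chlorotriethylsilane CC[Si](Cl)(CC)CC
Why: Standard silyl ether formation masks the secondary alcohol as a triethylsilyl ether that can later be removed in the presence of a tert-butyldimethylsilyl ether.

Step 6
Reactants: 6 (2S,4R)-2,4-dimethyl-5-(triethylsilyloxy)hexyl acetate
Product: 7 (2S,4R)-2,4-dimethyl-5-(triethylsilyloxy)hexan-1-ol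
Conditions: K2CO3 (0.2 equiv), MeOH, 0 °C
Reagents that add atoms: none
Why: Base-catalysed transesterification (methanolysis) cleaves the primary acetate while the secondary silyl ether and both stereocentres are unaffected.

Step 7
Reactants: 7 (2S,4R)-2,4-dimethyl-5-(triethylsilyloxy)hexan-1-ol
Product: 8 (2S,4R)-2,4-dimethyl-5-(triethylsilyloxy)hexanal
Conditions: Dess–Martin periodinane, CH2Cl2, 0 °C to rt
Reagents that add atoms: none
Why: Dess–Martin oxidation gives the α-methyl aldehyde without epimerising C4, and it is used directly in step 10.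

Step 8
Reactants: 9 methyl tetronate (4-methoxyfuran-2(5H)-one)
Product: 11 (±)-5-[(dimethylamino)methyl]-4-methoxyfuran-2(5H)-one, via lithium 4-methoxyfuran-2-olate 10 (not isolated)
Conditions: LiN(iPr)2 (1.05 equiv), THF, −78 °C; then N,N-dimethylmethyleneiminium iodide, −78 °C to 0 °C
Reagents that add atoms: N,N-dimethylmethyleneiminium iodide C=[N+](C)C.[I-]
Why: The amide base removes a C5 proton to give the aromatic furanolate, which is aminomethylated at C5 by the preformed iminium salt (Mannich reaction); the new centre is racemic and is destroyed in step 9.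

Step 9
Reactants: 11 (±)-5-[(dimethylamino)methyl]-4-methoxyfuran-2(5H)-one
Product: 13 4-methoxy-5-methylenefuran-2(5H)-one, via trimethylammonium iodide 12 (not isolated)
Conditions: MeI, MeOH, rt; then aq. NaHCO3, CH2Cl2, rt
Reagents that add atoms: none
Why: N-Methylation turns the amine into a leaving group and mild base triggers E1cB (Hofmann-type) elimination across C5 to the exocyclic methylene, the standard methylenation of a Mannich base.

Step 10
Reactants: 13 4-methoxy-5-methylenefuran-2(5H)-one; 8 (2S,4R)-2,4-dimethyl-5-(triethylsilyloxy)hexanal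
Product: 15 3-[(2S,4R)-1-hydroxy-2,4-dimethyl-5-(triethylsilyloxy)hexyl]-4-methoxy-5-methylenefuran-2(5H)-one (epimers at C3 and C7), via 3-lithio-5-methylenetetronate 14 (not isolated)
Conditions: LiN(iPr)2 (1.05 equiv), THF, −78 °C, 15 min; then 8, −78 °C; then H2O
Reagents that add atoms: none
Why: With no C5 hydrogen left the base removes the vinylic C3 proton (between the lactone carbonyl and the methoxy group) and the alkenyllithium adds 1,2 to the aldehyde (aldol-type carbonyl addition) to forge C2–C3; the C3 carbinol epimers converge on oxidation in step 20 and C4 is not epimerised at −78 °C.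

Step 11
Reactants: 15 3-[(2S,4R)-1-hydroxy-2,4-dimethyl-5-(triethylsilyloxy)hexyl]-4-methoxy-5-methylenefuran-2(5H)-one
Product: 16 3-[(2S,4R)-1-(tert-butyldimethylsilyloxy)-2,4-dimethyl-5-(triethylsilyloxy)hexyl]-4-methoxy-5-methylenefuran-2(5H)-one
Conditions: TBSOTf, 2,6-lutidine, CH2Cl2, −78 °C to 0 °C
Reagents that add atoms: tert-butyldimethylsilyl triflate CC(C)(C)[Si](C)(C)OS(=O)(=O)C(F)(F)F
Why: A silyl triflate with a hindered pyridine base silylates the hindered secondary alcohol (silyl ether formation), so that C3 is not a carbonyl group during the enolate chemistry of step 17.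

Step 12
Reactants: 16 3-[(2S,4R)-1-(tert-butyldimethylsilyloxy)-2,4-dimethyl-5-(triethylsilyloxy)hexyl]-4-methoxy-5-methylenefuran-2(5H)-one
Product: 17 3-[(2S,4R)-1-(tert-butyldimethylsilyloxy)-5-hydroxy-2,4-dimethylhexyl]-4-methoxy-5-methylenefuran-2(5H)-one
Conditions: HF·pyridine, pyridine, THF, 0 °C
Reagents that add atoms: none
Why: Buffered HF·pyridine cleaves the triethylsilyl ether far faster than the more hindered tert-butyldimethylsilyl ether (selective desilylation), freeing only the C7 hydroxyl.

Step 13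
Reactants: 17 3-[(2S,4R)-1-(tert-butyldimethylsilyloxy)-5-hydroxy-2,4-dimethylhexyl]-4-methoxy-5-methylenefuran-2(5H)-one
Product: 18 3-[(2S,4R)-1-(tert-butyldimethylsilyloxy)-2,4-dimethyl-5-oxohexyl]-4-methoxy-5-methylenefuran-2(5H)-one
Conditions: Dess–Martin periodinane, CH2Cl2, 0 °C to rt
Reagents that add atoms: none
Why: Dess–Martin oxidation gives the C7 methyl ketone, which removes the C7 epimer mixture and leaves the adjacent C6 centre intact under non-basic conditions.

Step 14
Reactants: 19 tiglic aldehyde ((E)-2-methylbut-2-enal); 20 ethyl (triphenylphosphoranylidene)acetate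
Product: 21 ethyl (2E,4E)-4-methylhexa-2,4-dienoate
Conditions: toluene, 80 °C
Reagents that add atoms: none
Why: Wittig olefination with a stabilised ylide gives the new C10=C11 double bond with high E selectivity and does not isomerise the existing E-trisubstituted alkene.

Step 15
Reactants: 21 ethyl (2E,4E)-4-methylhexa-2,4-dienoate
Product: 22 (2E,4E)-4-methylhexa-2,4-dien-1-ol
Conditions: i-Bu2AlH (2.2 equiv), CH2Cl2, −78 °C; then H2O
Reagents that add atoms: none
Why: Diisobutylaluminium hydride reduces the conjugated ester 1,2 to the allylic alcohol at low temperature without touching the diene (hydride reduction).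

Step 16
Reactants: 22 (2E,4E)-4-methylhexa-2,4-dien-1-ol
Product: 23 (2E,4E)-4-methylhexa-2,4-dienal
Conditions: MnO2 (excess), CH2Cl2, rt
Reagents that add atoms: none
Why: MnO2 oxidises the allylic alcohol to the dienal without double-bond isomerisation or over-oxidation (allylic oxidation).

Step 17
Reactants: 18 3-[(2S,4R)-1-(tert-butyldimethylsilyloxy)-2,4-dimethyl-5-oxohexyl]-4-methoxy-5-methylenefuran-2(5H)-one; 23 (2E,4E)-4-methylhexa-2,4-dienal
Product: 25 3-[(2S,4R,8E,10E)-1-(tert-butyldimethylsilyloxy)-7-hydroxy-2,4,10-trimethyl-5-oxododeca-8,10-dienyl]-4-methoxy-5-methylenefuran-2(5H)-one (epimers at C3 and C9), via lithium enolate 24 (not isolated)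
Conditions: LiN(iPr)2 (1.05 equiv), THF, −78 °C, 30 min; then 23, −78 °C; then H2O
Reagents that add atoms: none
Why: Kinetic deprotonation takes place at the methyl group and not at the C6 methine, and the lithium enolate adds 1,2 to the dienal (crossed aldol addition) to forge C8–C9 and join the C1–C8 and C9–C13 fragments; the C9 carbinol epimers do not matter because that centre is removed in step 18.

Step 18
Reactants: 25 3-[(2S,4R,8E,10E)-1-(tert-butyldimethylsilyloxy)-7-hydroxy-2,4,10-trimethyl-5-oxododeca-8,10-dienyl]-4-methoxy-5-methylenefuran-2(5H)-one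
Product: 27 3-[(2S,4R,6E,8E,10E)-1-(tert-butyldimethylsilyloxy)-2,4,10-trimethyl-5-oxododeca-6,8,10-trienyl]-4-methoxy-5-methylenefuran-2(5H)-one, via C9 mesylate 26 (not isolated)
Conditions: MsCl, Et3N (excess), CH2Cl2, 0 °C to rt
Reagents that add atoms: none
Why: Mesylation followed by E1cB elimination through the ketone enolate completes the aldol condensation and gives the thermodynamically favoured 8E-enone in conjugation with the diene.

Step 19
Reactants: 27 3-[(2S,4R,6E,8E,10E)-1-(tert-butyldimethylsilyloxy)-2,4,10-trimethyl-5-oxododeca-6,8,10-trienyl]-4-methoxy-5-methylenefuran-2(5H)-one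
Product: 28 3-[(2S,4R,6E,8E,10E)-1-hydroxy-2,4,10-trimethyl-5-oxododeca-6,8,10-trienyl]-4-methoxy-5-methylenefuran-2(5H)-one
Conditions: HF·pyridine (excess), THF, 0 °C to rt
Reagents that add atoms: none
Why: Excess HF·pyridine removes the remaining silyl ether (fluoride-mediated desilylation) without affecting the trienone or the methyl enol ether.

Step 20
Reactants: 28 3-[(2S,4R,6E,8E,10E)-1-hydroxy-2,4,10-trimethyl-5-oxododeca-6,8,10-trienyl]-4-methoxy-5-methylenefuran-2(5H)-one
Product: 29 (2S,4R,6E,8E,10E)-1-(4-methoxy-5-methylene-2-oxo-2,5-dihydrofuran-3-yl)-2,4,10-trimethyldodeca-6,8,10-triene-1,5-dione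
Conditions: Dess–Martin periodinane, CH2Cl2, 0 °C to rt
Reagents that add atoms: none
Why: Dess–Martin oxidation converts the C3 carbinol to the ketone, which removes the last epimer mixture and turns the exocyclic methylene into an acyl-activated, chelating dienophile.

Step 21
Reactants: 29 (2S,4R,6E,8E,10E)-1-(4-methoxy-5-methylene-2-oxo-2,5-dihydrofuran-3-yl)-2,4,10-trimethyldodeca-6,8,10-triene-1,5-dione
Product: 30 Diels–Alder macrocycle (4S,6R,8E,10S,13S,15S): O-methyl spirotetronate on a C11=C12 cyclohexene bridged from C2 to C10 by the 3,7-dioxo-4,6-dimethyl-8E-ene chain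
Conditions: La(OTf)3 (10 mol%), BHT (cat.), toluene (0.005 M), 100 °C
Reagents that add atoms: none
Why: A Lewis-acid-assisted intramolecular Diels–Alder reaction between the exocyclic C14=C15 dienophile and the 10E,12E-diene closes the cyclohexene and the eleven-membered ring at once; the two outward diene substituents (C9 and the C13 methyl) end up cis, the tether forces C16 onto the same face as C9, and the syn-4,6-dimethyl tether selects the diene face so that C10, C13 and C15 are all S, by analogy with the parent system without the C12 methyl, which is expected to give one diastereomer.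

Step 22
Reactants: 30 Diels–Alder macrocycle (4S,6R,8E,10S,13S,15S)
Product: 31 11,12-epoxide of 30 (11S,12R; epoxide oxygen anti to C16)
Conditions: dimethyldioxirane (1.1 equiv), acetone, 0 °C
Reagents that add atoms: dimethyldioxirane CC1(C)OO1
Why: Dimethyldioxirane epoxidises the isolated electron-rich trisubstituted C11=C12 alkene in preference to the enone and the acyl-substituted tetronate alkene (electrophilic epoxidation), from the ring face opposite C16, C9 and the C13 methyl, which sets 11S and 12R.

Step 23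
Reactants: 31 11,12-epoxide of 30
Product: 33 macrocyclic enone (4S,6R,8E,10S,11S,12S,13S,15S) with the C16–O–C12 ether bridge (2-oxabicyclo[2.2.2]octane) and free 11-OH, via lithium tetronate 32 (not isolated)
Conditions: LiCl (5 equiv), DMSO, 50 °C; then p-TsOH·H2O (1.1 equiv), rt
Reagents that add atoms: none
Why: Chloride removes the methyl group of the vinylogous carbonate by SN2 dealkylation and, once protonated, the tetronate oxygen on C16 opens the epoxide at the tertiary carbon C12 with inversion (intramolecular 6-exo epoxide opening), which gives the oxabicyclo[2.2.2]octane with 12S and leaves the 11S hydroxyl.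

Step 24
Reactants: 33 macrocyclic enone (4S,6R,8E,10S,11S,12S,13S,15S)
Product: 35 abyssomicin N (4S,6R,8R,10S,11S,12S,13S,15S,16R), via lithium C7 enolate 34 (not isolated)
Conditions: LiBH(s-Bu)3 (1.5 equiv), THF, −78 °C to −40 °C; then H2O
Reagents that add atoms: none
Why: Conjugate hydride addition to C9 of the strained enone gives the C7 enolate, whose C8 adds across the ring to C16 of the doubly activated tetronate alkene (reductive transannular Michael addition); the cage allows bond formation only on the C10 side of C16 with C7 cis to C2, which fixes 8R and 16R, and protonation of the resulting β-keto lactone enolate gives the hydrogen-bonded exocyclic enol of the target.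

## Compound list

1 | meso-2,4-dimethylglutaric anhydride (cis-3,5-dimethyloxane-2,6-dione) | C[C@H]1C[C@@H](C)C(=O)OC1=O | starting material
2 | meso-2,4-dimethylpentane-1,5-diol | C[C@@H](CO)C[C@H](C)CO | intermediate
3 | (2S,4R)-5-hydroxy-2,4-dimethylpentyl acetate | C[C@@H](CO)C[C@H](C)COC(C)=O | intermediate
4 | (2S,4R)-2,4-dimethyl-5-oxopentyl acetate | C[C@@H](C=O)C[C@H](C)COC(C)=O | intermediate
5 | (2S,4R)-5-hydroxy-2,4-dimethylhexyl acetate, C5 epimers | C[C@@H](C(C)O)C[C@H](C)COC(C)=O | intermediate
6 | (2S,4R)-2,4-dimethyl-5-(triethylsilyloxy)hexyl acetate, C5 epimers | C[C@@H](C(C)O[Si](CC)(CC)CC)C[C@H](C)COC(C)=O | intermediate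
7 | (2S,4R)-2,4-dimethyl-5-(triethylsilyloxy)hexan-1-ol, C5 epimers | C[C@@H](C(C)O[Si](CC)(CC)CC)C[C@H](C)CO | intermediate
8 | (2S,4R)-2,4-dimethyl-5-(triethylsilyloxy)hexanal, C5 epimers | C[C@@H](C(C)O[Si](CC)(CC)CC)C[C@H](C)C=O | intermediate
9 | methyl tetronate (4-methoxyfuran-2(5H)-one) | COC1=CC(=O)OC1 | starting material
10 | lithium 4-methoxyfuran-2-olate (C5-deprotonated methyl tetronate) | [Li+].[O-]c1cc(OC)co1 | intermediate
11 | (±)-5-[(dimethylamino)methyl]-4-methoxyfuran-2(5H)-one | COC1=CC(=O)OC1CN(C)C | intermediate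
12 | [(3-methoxy-5-oxo-2,5-dihydrofuran-2-yl)methyl]trimethylammonium iodide | COC1=CC(=O)OC1C[N+](C)(C)C.[I-] | intermediate
13 | 4-methoxy-5-methylenefuran-2(5H)-one | COC1=CC(=O)OC1=C | intermediate
14 | 3-lithio-4-methoxy-5-methylenefuran-2(5H)-one | [Li]C1=C(OC)C(=C)OC1=O | intermediate
15 | 3-[(2S,4R)-1-hydroxy-2,4-dimethyl-5-(triethylsilyloxy)hexyl]-4-methoxy-5-methylenefuran-2(5H)-one, epimers at C3 and C7 | C[C@@H](C(C)O[Si](CC)(CC)CC)C[C@H](C)C(O)C1=C(OC)C(=C)OC1=O | intermediate
16 | 3-[(2S,4R)-1-(tert-butyldimethylsilyloxy)-2,4-dimethyl-5-(triethylsilyloxy)hexyl]-4-methoxy-5-methylenefuran-2(5H)-one | C[C@@H](C(C)O[Si](CC)(CC)CC)C[C@H](C)C(O[Si](C)(C)C(C)(C)C)C1=C(OC)C(=C)OC1=O | intermediate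
17 | 3-[(2S,4R)-1-(tert-butyldimethylsilyloxy)-5-hydroxy-2,4-dimethylhexyl]-4-methoxy-5-methylenefuran-2(5H)-one | C[C@@H](C(C)O)C[C@H](C)C(O[Si](C)(C)C(C)(C)C)C1=C(OC)C(=C)OC1=O | intermediate
18 | 3-[(2S,4R)-1-(tert-butyldimethylsilyloxy)-2,4-dimethyl-5-oxohexyl]-4-methoxy-5-methylenefuran-2(5H)-one, C3 epimers | C[C@@H](C(C)=O)C[C@H](C)C(O[Si](C)(C)C(C)(C)C)C1=C(OC)C(=C)OC1=O | intermediate
19 | tiglic aldehyde ((E)-2-methylbut-2-enal) | C/C=C(\C)C=O | starting material
20 | ethyl (triphenylphosphoranylidene)acetate | CCOC(=O)C=P(c1ccccc1)(c1ccccc1)c1ccccc1 | starting material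
21 | ethyl (2E,4E)-4-methylhexa-2,4-dienoate | C/C=C(C)/C=C/C(=O)OCC | intermediate
22 | (2E,4E)-4-methylhexa-2,4-dien-1-ol | C/C=C(C)/C=C/CO | intermediate
23 | (2E,4E)-4-methylhexa-2,4-dienal | C/C=C(C)/C=C/C=O | intermediate
24 | lithium enolate of 18 (C7 oxygen, C7=C8 double bond) | [Li+].C[C@@H](C(=C)[O-])C[C@H](C)C(O[Si](C)(C)C(C)(C)C)C1=C(OC)C(=C)OC1=O | intermediate
25 | 3-[(2S,4R,8E,10E)-1-(tert-butyldimethylsilyloxy)-7-hydroxy-2,4,10-trimethyl-5-oxododeca-8,10-dienyl]-4-methoxy-5-methylenefuran-2(5H)-one, epimers at C3 and C9 | C[C@@H](C(=O)CC(O)/C=C/C(C)=C/C)C[C@H](C)C(O[Si](C)(C)C(C)(C)C)C1=C(OC)C(=C)OC1=O | intermediate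
26 | C9 methanesulfonate of 25 | C[C@@H](C(=O)CC(OS(C)(=O)=O)/C=C/C(C)=C/C)C[C@H](C)C(O[Si](C)(C)C(C)(C)C)C1=C(OC)C(=C)OC1=O | intermediate
27 | 3-[(2S,4R,6E,8E,10E)-1-(tert-butyldimethylsilyloxy)-2,4,10-trimethyl-5-oxododeca-6,8,10-trienyl]-4-methoxy-5-methylenefuran-2(5H)-one, C3 epimers | C[C@@H](C(=O)/C=C/C=C/C(C)=C/C)C[C@H](C)C(O[Si](C)(C)C(C)(C)C)C1=C(OC)C(=C)OC1=O | intermediate
28 | 3-[(2S,4R,6E,8E,10E)-1-hydroxy-2,4,10-trimethyl-5-oxododeca-6,8,10-trienyl]-4-methoxy-5-methylenefuran-2(5H)-one, C3 epimers | C[C@@H](C(=O)/C=C/C=C/C(C)=C/C)C[C@H](C)C(O)C1=C(OC)C(=C)OC1=O | intermediate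
29 | (2S,4R,6E,8E,10E)-1-(4-methoxy-5-methylene-2-oxo-2,5-dihydrofuran-3-yl)-2,4,10-trimethyldodeca-6,8,10-triene-1,5-dione | C[C@@H](C(=O)/C=C/C=C/C(C)=C/C)C[C@H](C)C(=O)C1=C(OC)C(=C)OC1=O | intermediate
30 | Diels–Alder macrocycle (4S,6R,8E,10S,13S,15S): C15-spiro 4-methoxybutenolide on a C11=C12 cyclohexene (12,13-dimethyl), bridged C2 to C10 by the 3,7-dioxo-4,6-dimethyl-8E-ene chain | C[C@@H]1C[C@H](C)C(=O)C2=C(OC)[C@]3(OC2=O)C[C@H](C)C(C)=C[C@@H]3/C=C/C1=O | intermediate
31 | 11,12-epoxide of 30 (11S,12R; oxygen anti to C16) | C[C@@H]1C[C@H](C)C(=O)C2=C(OC)[C@]3(OC2=O)C[C@H](C)[C@@]4(C)O[C@H]4[C@@H]3/C=C/C1=O | intermediate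
32 | lithium tetronate of 31 (O-demethylated at C16) | [Li+].C[C@@H]1C[C@H](C)C(=O)C2=C([O-])[C@]3(OC2=O)C[C@H](C)[C@@]4(C)O[C@H]4[C@@H]3/C=C/C1=O | intermediate
33 | macrocyclic enone (4S,6R,8E,10S,11S,12S,13S,15S): tetronate C16–O–C12 ether bridge (2-oxabicyclo[2.2.2]octane), 11-OH, 12,13-dimethyl, eleven-membered 3,7-dioxo-4,6-dimethyl-8E-ene ring | C[C@@H]1C[C@H](C)C(=O)C2=C3O[C@@]4(C)[C@@H](C)C[C@]3(OC2=O)[C@@H](/C=C/C1=O)[C@@H]4O | intermediate
34 | lithium C7 enolate of 8,9-dihydro-33 | [Li+].C[C@@H]1C[C@H](C)C(=O)C2=C3O[C@@]4(C)[C@@H](C)C[C@]3(OC2=O)[C@@H](CC=C1[O-])[C@@H]4O | intermediate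
35 | abyssomicin N (4S,6R,8R,10S,11S,12S,13S,15S,16R) | C[C@@H]1C[C@H](C)/C(O)=C2/C(=O)O[C@]34C[C@H](C)[C@]5(C)O[C@]23[C@@H](C[C@H]4[C@@H]5O)C1=O | target

## Totals and risks

Total step count: 24.
Longest linear sequence: 19 steps (steps 1–7, 10–13, 17–24).

Three steps most likely to fail:

Step 21 (macrocyclising Diels–Alder). The diene is part of an electron-poor, polymerisable trienone, and the extra C12 methyl is untested in this cyclisation. The fallback sets out from aldol product 25 and keeps C9 saturated during the cycloaddition. Acetylation of the C9 hydroxyl (Ac2O, pyridine, 0 °C) gives the β-acetoxy ketone F1. HF·pyridine then frees the C3 alcohol F2, and Dess–Martin oxidation gives the 8,9-dihydro-9-acetoxy analogue of 29, F3. In F3 the diene is isolated and more electron-rich, and heating (toluene, 110 °C, BHT, high dilution) gives the 9-acetoxy cycloadduct F4. DBU in CH2Cl2 then eliminates the acetate to the 8E-enone, and the route is rejoined at 30.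

Step 24 (reductive transannular Michael addition). The hydride may add 1,2 to C7 or the enolate may be quenched before it cyclises. The fallback sets out from 33 and separates reduction from cyclisation. 1,4-Hydrosilylation with Et3SiH and catalytic RhCl(PPh3)3 (THF, 50 °C) gives the isolable C7 triethylsilyl enol ether F5. Bu4NF in THF at −78 °C then releases the enolate for the transannular Michael addition to C16 (TiCl4 at −78 °C as a Mukaiyama–Michael alternative), and the route is rejoined at 35.

Step 10 (vinylic lithiation of the 5-methylene tetronate and addition to 8). The exocyclic methylene is a Michael acceptor for the amide base, and the lithio species can oligomerise. The fallback sets out from 13 and avoids any amide base. Bromination at C3 (N-bromosuccinimide, MeCN, rt) gives 3-bromo-4-methoxy-5-methylenefuran-2(5H)-one F6. Bromine–magnesium exchange with i-PrMgCl·LiCl (THF, −40 °C) gives the alkenylmagnesium reagent, which adds to aldehyde 8, and the route is rejoined at 15.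

## Further compounds

F1 | step 21 | C9 acetate of 25 (C3 silyl ether retained) | C[C@@H](C(=O)CC(OC(C)=O)/C=C/C(C)=C/C)C[C@H](C)C(O[Si](C)(C)C(C)(C)C)C1=C(OC)C(=C)OC1=O
F2 | step 21 | C3 alcohol from F1 (C9 acetate retained) | C[C@@H](C(=O)CC(OC(C)=O)/C=C/C(C)=C/C)C[C@H](C)C(O)C1=C(OC)C(=C)OC1=O
F3 | step 21 | 8,9-dihydro-9-acetoxy analogue of 29 | C[C@@H](C(=O)CC(OC(C)=O)/C=C/C(C)=C/C)C[C@H](C)C(=O)C1=C(OC)C(=C)OC1=O
F4 | step 21 | 8,9-dihydro-9-acetoxy analogue of 30 | C[C@@H]1C[C@H](C)C(=O)C2=C(OC)[C@]3(OC2=O)C[C@H](C)C(C)=C[C@@H]3C(OC(C)=O)CC1=O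
F5 | step 24 | C7 triethylsilyl enol ether of 8,9-dihydro-33 | C[C@@H]1C[C@H](C)C(=O)C2=C3O[C@@]4(C)[C@@H](C)C[C@]3(OC2=O)[C@@H](CC=C1O[Si](CC)(CC)CC)[C@@H]4O
F6 | step 10 | 3-bromo-4-methoxy-5-methylenefuran-2(5H)-one | COC1=C(Br)C(=O)OC1=C
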